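**Retrosynthetic overview**
1. The two formyl groups are installed last, by Vilsmeier–Haack diformylation of the 5,7-dihydroxychroman 29.
2. The pyran ring is formed last: O–C1 by reductive etherification of keto-triol 26, and C1′–C2 by the late SN1 union of silyl enol ether 14 (C15 unit) with benzylic acetate 23 (C11 aryl unit).
3. Fragment 14: cyclopentanone ring by [Rh(dppe)]ClO4-catalysed hydroacylation of aldehyde 10; spiro carbon by deconjugative allylation of enal 7; 7 from 6-methylcyclohexenone by Cu(OTf)2/phosphoramidite conjugate addition of i-Pr2Zn and Shapiro formylation.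
4. Fragment 23: resorcinol → C–H borylation/oxidation → tris-MOM phloroglucinol → ortho-lithiation, isovaleraldehyde, acetylation.
5. Ring order: cyclohexene (from 1) → spiro-cyclopentanone → (benzene ring bought) → pyran ring.

Assumption: racemic 6-methylcyclohex-2-en-1-one (1) is bought as such. Locants: spiro[4.5]decane numbering for the terpenoid unit (C5 = spiro atom, C1 = carbonyl/ether carbon, C2 and C10 methyl-bearing, C6=C7 alkene); C1′ = benzylic carbon. Target = (1S,2R,5R,10R,1′S).

**Route**

Step 1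
Reactants: 1 rac-6-methylcyclohex-2-en-1-one; 2 diisopropylzinc
Product: 4 (2R,5R)-2-methyl-5-(propan-2-yl)cyclohexan-1-one, via isopropylzinc enolate 3 (not isolated)
Conditions: Cu(OTf)2 (2 mol %), (R,S,S)-BINOL N,N-bis(1-phenylethyl)phosphoramidite (4 mol %), toluene, −30 °C; 1 M HCl; then NaOMe (0.2 equiv), MeOH, 25 °C
Reagents that add atoms: none
Why: Asymmetric conjugate addition in which the Cu(OTf)2/phosphoramidite complex delivers isopropyl to one face of the β-carbon of both enantiomers of 1 (sets 5R; the ligand antipode is the one that gives R), after which base equilibration of the α-methyl centre gives the diequatorial trans isomer (2R, about 9:1), the rest being removed at the crystalline hydrazone 5.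

Step 2
Reactants: 4 (2R,5R)-2-methyl-5-(propan-2-yl)cyclohexan-1-one
Product: 5 2,4,6-tri(propan-2-yl)benzenesulfonyl hydrazone of 4
Conditions: 2,4,6-(i-Pr)3C6H2SO2NHNH2 (1.05 equiv), HCl (cat.), THF, 25 °C; recrystallise from MeOH
Reagents that add atoms: 2,4,6-tri(propan-2-yl)benzenesulfonyl hydrazide, CC(C)c1cc(C(C)C)c(S(=O)(=O)NN)c(C(C)C)c1
Why: Acid-catalysed hydrazone condensation that leaves the α-centre at its thermodynamic trans configuration, and crystallisation upgrades diastereomeric and enantiomeric purity.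

Step 3
Reactants: 5 2,4,6-tri(propan-2-yl)benzenesulfonyl hydrazone of 4
Product: 7 (3S,6R)-6-methyl-3-(propan-2-yl)cyclohex-1-ene-1-carbaldehyde, via vinyllithium 6 (not isolated)
Conditions: n-BuLi (2.2 equiv), THF–TMEDA, −78 → 0 °C; DMF, −78 → 0 °C; H2O
Reagents that add atoms: N,N-dimethylformamide, CN(C)C=O
Why: Shapiro reaction in which the dianion forms at the less substituted α-CH2, loss of sulfinate and N2 gives the vinyllithium, and DMF formylates it, with neither existing stereocentre touched (the descriptor at the isopropyl carbon changes only through CIP priorities).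

Step 4
Reactants: 7 (3S,6R)-6-methyl-3-(propan-2-yl)cyclohex-1-ene-1-carbaldehyde; 8 allyl bromide
Product: 10 (1R,6R)-6-methyl-3-(propan-2-yl)-1-(prop-2-en-1-yl)cyclohex-2-ene-1-carbaldehyde, via potassium dienolate 9 (not isolated)
Conditions: KOt-Bu (1.2 equiv), THF, −20 °C; 8, −20 → 0 °C
Reagents that add atoms: none
Why: Deconjugative α-alkylation of the γ-deprotonated extended dienolate, in which allyl bromide attacks the α-carbon anti to the adjacent methyl group (held pseudo-axial by A(1,3) strain with the exocyclic enolate), setting the quaternary centre with CHO cis to CH3 (1R) and moving the alkene to C2=C3.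

Step 5
Reactants: 10 (1R,6R)-6-methyl-3-(propan-2-yl)-1-(prop-2-en-1-yl)cyclohex-2-ene-1-carbaldehyde
Product: 11 (5R,10R)-10-methyl-7-(propan-2-yl)spiro[4.5]dec-6-en-1-one
Conditions: [Rh(nbd)(dppe)]ClO4 (5 mol %, pre-treated with H2), CH2Cl2, 25 °C
Reagents that add atoms: none
Why: Intramolecular alkene hydroacylation of a 4-pentenal to a cyclopentanone, favoured by the α-quaternary centre (no enolisation, Thorpe–Ingold effect), with the ring alkene and both stereocentres left untouched.

Step 6
Reactants: 11 (5R,10R)-10-methyl-7-(propan-2-yl)spiro[4.5]dec-6-en-1-one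
Product: 13 (2RS,5R,10R)-2,10-dimethyl-7-(propan-2-yl)spiro[4.5]dec-6-en-1-one, via lithium enolate 12 (not isolated)
Conditions: LiN(i-Pr)2 (1.05 equiv), THF, −78 °C; MeI, −78 → 0 °C
Reagents that add atoms: iodomethane, CI
Why: Enolate alkylation at C2, the only enolisable position because C5 is quaternary, giving a C2 epimer mixture whose configuration is erased in step 7.

Step 7
Reactants: 13 (2RS,5R,10R)-2,10-dimethyl-7-(propan-2-yl)spiro[4.5]dec-6-en-1-one
Product: 14 tert-butyl{[(5R,10R)-2,10-dimethyl-7-(propan-2-yl)spiro[4.5]deca-1,6-dien-1-yl]oxy}dimethylsilane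
Conditions: TBSOTf (1.3 equiv), Et3N (2 equiv), CH2Cl2, 0 → 25 °C
Reagents that add atoms: tert-butyldimethylsilyl trifluoromethanesulfonate, CC(C)(C)[Si](C)(C)OS(=O)(=O)C(F)(F)F
Why: Soft enolisation with O-silylation gives the only possible, tetrasubstituted silyl enol ether, so both C2 epimers converge.

Step 8
Reactants: 15 resorcinol
Product: 16 1,3-bis(methoxymethoxy)benzene
Conditions: NaH (2.4 equiv), DMF, 0 °C; MOMCl (2.4 equiv), 0 → 25 °C
Reagents that add atoms: chloromethyl methyl ether, COCCl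
Why: Williamson-type O-alkylation of the bis-phenoxide (MOM protection).

Step 9
Reactants: 16 1,3-bis(methoxymethoxy)benzene
Product: 17 2-[3,5-bis(methoxymethoxy)phenyl]-4,4,5,5-tetramethyl-1,3,2-dioxaborolane
Conditions: [Ir(OMe)(cod)]2 (1.5 mol %), 4,4′-di-tert-butyl-2,2′-bipyridine (3 mol %), B2pin2 (0.55 equiv), hexane, 60 °C
Reagents that add atoms: bis(pinacolato)diboron, CC1(C)OB(OC1(C)C)B1OC(C)(C)C(C)(C)O1
Why: Sterically controlled aromatic C–H borylation, which goes to the only C–H not ortho to a substituent (C5).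

Step 10
Reactants: 17 2-[3,5-bis(methoxymethoxy)phenyl]-4,4,5,5-tetramethyl-1,3,2-dioxaborolane
Product: 18 3,5-bis(methoxymethoxy)phenol
Conditions: 30 % H2O2 (3 equiv), NaOH (0.1 equiv), THF–H2O, 0 → 25 °C
Reagents that add atoms: hydrogen peroxide, OO
Why: Boronate oxidation by 1,2-aryl shift from boron to peroxide oxygen, with the MOM ethers stable to base.

Step 11
Reactants: 18 3,5-bis(methoxymethoxy)phenol
Product: 19 1,3,5-tris(methoxymethoxy)benzene
Conditions: NaH (1.2 equiv), DMF, 0 °C; MOMCl (1.2 equiv), 0 → 25 °C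
Reagents that add atoms: chloromethyl methyl ether, COCCl
Why: Williamson-type O-alkylation (MOM protection) giving a C3-symmetric arene whose three ring C–H bonds are equivalent.

Step 12
Reactants: 19 1,3,5-tris(methoxymethoxy)benzene; 20 3-methylbutanal
Product: 22 rac-3-methyl-1-[2,4,6-tris(methoxymethoxy)phenyl]butan-1-ol, via aryllithium 21 (not isolated)
Conditions: n-BuLi (1.1 equiv), TMEDA, THF, 0 °C; 20, −78 → 0 °C; H2O
Reagents that add atoms: none
Why: Directed ortho-metalation between two OMOM groups followed by 1,2-addition to the aldehyde, giving a racemic carbinol centre that is ionised later.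

Step 13
Reactants: 22 rac-3-methyl-1-[2,4,6-tris(methoxymethoxy)phenyl]butan-1-ol
Product: 23 rac-3-methyl-1-[2,4,6-tris(methoxymethoxy)phenyl]butyl acetate
Conditions: Ac2O (1.5 equiv), Et3N (2 equiv), DMAP (5 mol %), CH2Cl2, 0 °C; used after filtration through Et3N-deactivated silica
Reagents that add atoms: acetic anhydride, CC(=O)OC(C)=O
Why: DMAP-catalysed O-acylation turns the hydroxyl into a leaving group that ionises without releasing protic acid.

Step 14
Reactants: 14 tert-butyl{[(5R,10R)-2,10-dimethyl-7-(propan-2-yl)spiro[4.5]deca-1,6-dien-1-yl]oxy}dimethylsilane; 23 rac-3-methyl-1-[2,4,6-tris(methoxymethoxy)phenyl]butyl acetate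
Product: 25 (2R,5R,10R)-2,10-dimethyl-2-{(1R)-3-methyl-1-[2,4,6-tris(methoxymethoxy)phenyl]butyl}-7-(propan-2-yl)spiro[4.5]dec-6-en-1-one, via benzylic cation 24 (not isolated)
Conditions: TMSOTf (10 mol %), CH2Cl2, −78 → −50 °C; 23 (1.3 equiv)
Reagents that add atoms: none
Why: SN1 (Mukaiyama-type) alkylation in which C2 of 14 attacks the trialkoxybenzyl cation on its face anti to the methyl-bearing C10 arm of the spiro ring (sets 2R) through an open antiperiplanar transition state that places the cation's isobutyl group on the enol-oxygen/methyl side and its H toward the rigid spiro ring (sets 1′R); moderate selectivity is expected and the diastereomers are separated by chromatography.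

Step 15
Reactants: 25 (2R,5R,10R)-2,10-dimethyl-2-{(1R)-3-methyl-1-[2,4,6-tris(methoxymethoxy)phenyl]butyl}-7-(propan-2-yl)spiro[4.5]dec-6-en-1-one
Product: 26 (2R,5R,10R)-2,10-dimethyl-2-[(1R)-3-methyl-1-(2,4,6-trihydroxyphenyl)butyl]-7-(propan-2-yl)spiro[4.5]dec-6-en-1-one
Conditions: HCl (1.25 M in MeOH), 40 °C, argon; aqueous work-up
Reagents that add atoms: none
Why: Acid-catalysed transacetalisation removes the three MOM groups and traps the formaldehyde unit as dimethoxymethane so that it cannot alkylate the phloroglucinol ring, with no stereocentre affected.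

Step 16
Reactants: 26 (2R,5R,10R)-2,10-dimethyl-2-[(1R)-3-methyl-1-(2,4,6-trihydroxyphenyl)butyl]-7-(propan-2-yl)spiro[4.5]dec-6-en-1-one
Product: 29 (1S,2R,5R,10R,1′S)-5,7-dihydroxychroman (target without its two formyl groups), via lactol 27 (not isolated), via oxocarbenium ion 28 (not isolated)
Conditions: Et3SiH (5 equiv), CF3CO2H (10 equiv), CH2Cl2, −20 → 0 °C
Reagents that add atoms: none
Why: Reductive etherification (ionic hydrogenation) in which an ortho-OH closes onto the C1 ketone, the lactol ionises to the aryl oxocarbenium ion, and Et3SiH delivers hydride to C1 from the face of the angular methyl, because the other face is shielded by the pseudo-axial isobutyl group on C1′ and would give a strained trans-fused ring, so H-1, CH3-2 and H-1′ end cis (1S).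

Step 17
Reactants: 29 (1S,2R,5R,10R,1′S)-5,7-dihydroxychroman
Product: 31 target CNP0121396.3, via bis(iminium) dichloride 30 (not isolated)
Conditions: POCl3 (6 equiv), DMF (8 equiv), MeCN, 0 → 25 °C; then H2O, 50 °C
Reagents that add atoms: N,N-dimethylformamide, CN(C)C=O; water, O
Why: Vilsmeier–Haack formylation at the only two free, doubly activated aromatic positions, followed by hydrolysis of the bis(iminium) salt, with no stereocentre involved.

**Compound list**
1 | rac-6-methylcyclohex-2-en-1-one | CC1CCC=CC1=O | starting material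
2 | diisopropylzinc | CC(C)[Zn]C(C)C | starting material
3 | isopropylzinc (3S,6RS)-6-methyl-3-(propan-2-yl)cyclohex-1-en-1-olate | CC1CC[C@@H](C(C)C)C=C1O[Zn]C(C)C | intermediate
4 | (2R,5R)-2-methyl-5-(propan-2-yl)cyclohexan-1-one (trans) | C[C@@H]1CC[C@@H](C(C)C)CC1=O | intermediate
5 | 2,4,6-tri(propan-2-yl)benzenesulfonyl hydrazone of 4 (C=N geometry not defined) | C[C@@H]1CC[C@@H](C(C)C)CC1=NNS(=O)(=O)c1c(C(C)C)cc(C(C)C)cc1C(C)C | intermediate
6 | [(3S,6R)-6-methyl-3-(propan-2-yl)cyclohex-1-en-1-yl]lithium | [Li]C1=C[C@H](C(C)C)CC[C@H]1C | intermediate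
7 | (3S,6R)-6-methyl-3-(propan-2-yl)cyclohex-1-ene-1-carbaldehyde | O=CC1=C[C@H](C(C)C)CC[C@H]1C | intermediate
8 | allyl bromide (3-bromoprop-1-ene) | C=CCBr | starting material
9 | potassium [(6R)-6-methyl-3-(propan-2-yl)cyclohex-2-en-1-ylidene]methanolate | [K+].[O-]C=C1C=C(C(C)C)CC[C@H]1C | intermediate
10 | (1R,6R)-6-methyl-3-(propan-2-yl)-1-(prop-2-en-1-yl)cyclohex-2-ene-1-carbaldehyde (CHO cis to CH3) | C=CC[C@]1(C=O)C=C(C(C)C)CC[C@H]1C | intermediate
11 | (5R,10R)-10-methyl-7-(propan-2-yl)spiro[4.5]dec-6-en-1-one | O=C2CCC[C@@]21C=C(C(C)C)CC[C@H]1C | intermediate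
12 | lithium (5R,10R)-10-methyl-7-(propan-2-yl)spiro[4.5]deca-1,6-dien-1-olate | [Li]OC2=CCC[C@@]21C=C(C(C)C)CC[C@H]1C | intermediate
13 | (2RS,5R,10R)-2,10-dimethyl-7-(propan-2-yl)spiro[4.5]dec-6-en-1-one | O=C2C(C)CC[C@@]21C=C(C(C)C)CC[C@H]1C | intermediate
14 | tert-butyl{[(5R,10R)-2,10-dimethyl-7-(propan-2-yl)spiro[4.5]deca-1,6-dien-1-yl]oxy}dimethylsilane | CC(C)(C)[Si](C)(C)OC2=C(C)CC[C@@]21C=C(C(C)C)CC[C@H]1C | intermediate
15 | resorcinol (benzene-1,3-diol) | Oc1cccc(O)c1 | starting material
16 | 1,3-bis(methoxymethoxy)benzene | COCOc1cccc(OCOC)c1 | intermediate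
17 | 2-[3,5-bis(methoxymethoxy)phenyl]-4,4,5,5-tetramethyl-1,3,2-dioxaborolane | COCOc1cc(OCOC)cc(B2OC(C)(C)C(C)(C)O2)c1 | intermediate
18 | 3,5-bis(methoxymethoxy)phenol | COCOc1cc(O)cc(OCOC)c1 | intermediate
19 | 1,3,5-tris(methoxymethoxy)benzene | COCOc1cc(OCOC)cc(OCOC)c1 | intermediate
20 | 3-methylbutanal (isovaleraldehyde) | CC(C)CC=O | starting material
21 | [2,4,6-tris(methoxymethoxy)phenyl]lithium | [Li]c1c(OCOC)cc(OCOC)cc1OCOC | intermediate
22 | rac-3-methyl-1-[2,4,6-tris(methoxymethoxy)phenyl]butan-1-ol | CC(C)CC(O)c1c(OCOC)cc(OCOC)cc1OCOC | intermediate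
23 | rac-3-methyl-1-[2,4,6-tris(methoxymethoxy)phenyl]butyl acetate | CC(C)CC(OC(C)=O)c1c(OCOC)cc(OCOC)cc1OCOC | intermediate
24 | 3-methyl-1-[2,4,6-tris(methoxymethoxy)phenyl]butan-1-ylium (benzylic cation) | CC(C)C[CH+]c1c(OCOC)cc(OCOC)cc1OCOC | intermediate
25 | (2R,5R,10R)-2,10-dimethyl-2-{(1R)-3-methyl-1-[2,4,6-tris(methoxymethoxy)phenyl]butyl}-7-(propan-2-yl)spiro[4.5]dec-6-en-1-one | CC(C)C[C@H](c1c(OCOC)cc(OCOC)cc1OCOC)[C@@]1(C)CC[C@@]2(C=C(C(C)C)CC[C@H]2C)C1=O | intermediate
26 | (2R,5R,10R)-2,10-dimethyl-2-[(1R)-3-methyl-1-(2,4,6-trihydroxyphenyl)butyl]-7-(propan-2-yl)spiro[4.5]dec-6-en-1-one | CC(C)C[C@H](c1c(O)cc(O)cc1O)[C@@]1(C)CC[C@@]2(C=C(C(C)C)CC[C@H]2C)C1=O | intermediate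
27 | cyclic hemiketal (lactol) of 26: ortho-O bonded to C1, which also carries OH (both anomers) | CC(C)C[C@@H]1c2c(O)cc(O)cc2OC2(O)[C@]1(C)CC[C@@]21C=C(C(C)C)CC[C@H]1C | intermediate
28 | aryl oxocarbenium ion (ArO+=C1) derived from 27 | CC(C)C[C@@H]1c2c(O)cc(O)cc2[O+]=C2[C@]1(C)CC[C@@]21C=C(C(C)C)CC[C@H]1C | intermediate
29 | (1S,2R,5R,10R,1′S)-5,7-dihydroxychroman: cis-fused cyclopentane/pyran, with H-1, CH3-2 and H-1′ on one face and isobutyl on the cyclopentane side | CC(C)C[C@@H]1c2c(O)cc(O)cc2O[C@H]2[C@]1(C)CC[C@@]21C=C(C(C)C)CC[C@H]1C | intermediate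
30 | 6,8-bis(dimethyliminiomethyl) derivative of 29, dichloride | CC(C)C[C@@H]1c2c(O)c(C=[N+](C)C)c(O)c(C=[N+](C)C)c2O[C@H]2[C@]1(C)CC[C@@]21C=C(C(C)C)CC[C@H]1C.[Cl-].[Cl-] | intermediate
31 | CNP0121396.3: (1S,2R,5R,10R,1′S)-6,8-diformyl-5,7-dihydroxychroman | CC(C)C[C@@H]1c2c(O)c(C=O)c(O)c(C=O)c2O[C@H]2[C@]1(C)CC[C@@]21C=C(C(C)C)CC[C@H]1C | target

**Step count**
Total: 17 steps. Longest linear sequence: 11 steps (1–7, then 14–17). The second branch (steps 8–13, 6 steps) joins at step 14.

**Steps most likely to fail, and fallbacks**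

Step 14 (fragment union). The bond joins a fully substituted enol carbon to a hindered benzylic cation, TMSOTf can also activate the MOM acetals, and the C1′ configuration rests on an open transition state that may give only a modest ratio. The fallback sets C1′ afterwards by hydride delivery instead of by C–C bond formation. The epimer mixture is carried through steps 15 and 16, so the fallback sets out from 29 obtained together with its C1′ epimer F1. DDQ (1.1 equiv, CH2Cl2–MeNO2, 0 °C) removes the benzylic hydride para to the free phenol from both epimers and gives a single p-quinone methide F2. NaBH4 (MeOH–THF, −40 °C) then adds hydride to C1′ anti to the pseudo-axial cyclopentane CH2 (C3), on the face of the angular methyl, and the route comes back at 29.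

Step 16 (reductive etherification). Hydride may attack the other face of the oxocarbenium ion and give the trans-fused ether, and CF3CO2H/Et3SiH can also reduce the trisubstituted alkene. The fallback fixes C1 before ring closure and makes the aryl C–O bond instead. It sets out from 25: LiAlH4 (THF, 0 °C) attacks the cyclopentanone anti to the bulky arylalkyl group on C2 and gives the secondary alcohol F3 (OH cis to the arylalkyl group). HCl in MeOH (40 °C) removes the MOM groups to give the tetraol F4. TsOH (cat.) in toluene at 80 °C then lets the C1 hydroxyl add to the keto tautomer of the phloroglucinol ring with loss of water, so C1 keeps its configuration, and the route comes back at 29.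

Step 17 (double formylation). The reaction may stop at the mono-aldehyde, and the acid released can damage the alkene. The fallback introduces the formyl groups through halogen–lithium exchange. It sets out from 29: NBS (2.05 equiv, CH2Cl2, −78 °C) gives the 6,8-dibromide F5, and NaH/MOMCl gives the bis(methoxymethyl) ether F6. t-BuLi (4.2 equiv, THF, −78 °C) followed by DMF gives the dialdehyde F7, and HCl in MeOH (40 °C) removes the MOM groups, coming back at 31.

**Further compounds**
F1 | step 14 | C1′ epimer of 29 | CC(C)C[C@H]1c2c(O)cc(O)cc2O[C@H]2[C@]1(C)CC[C@@]21C=C(C(C)C)CC[C@H]1C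
F2 | step 14 | p-quinone methide of 29 (C1′=C exocyclic to the ring, C7 carbonyl, C5 hydroxyl) | CC(C)CC1=C2C(O)=CC(=O)C=C2O[C@H]2[C@]1(C)CC[C@@]21C=C(C(C)C)CC[C@H]1C
F3 | step 16 | C1 secondary alcohol from 25 (OH cis to the arylalkyl group on C2) | CC(C)C[C@H](c1c(OCOC)cc(OCOC)cc1OCOC)[C@@]1(C)CC[C@@]2(C=C(C(C)C)CC[C@H]2C)[C@H]1O
F4 | step 16 | tetraol from F3 (three phenols and the C1 alcohol) | CC(C)C[C@H](c1c(O)cc(O)cc1O)[C@@]1(C)CC[C@@]2(C=C(C(C)C)CC[C@H]2C)[C@H]1O
F5 | step 17 | 6,8-dibromide of 29 | CC(C)C[C@@H]1c2c(O)c(Br)c(O)c(Br)c2O[C@H]2[C@]1(C)CC[C@@]21C=C(C(C)C)CC[C@H]1C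
F6 | step 17 | 5,7-bis(methoxymethyl) ether of F5 | CC(C)C[C@@H]1c2c(OCOC)c(Br)c(OCOC)c(Br)c2O[C@H]2[C@]1(C)CC[C@@]21C=C(C(C)C)CC[C@H]1C
F7 | step 17 | 5,7-bis(methoxymethyl) ether of 31 | CC(C)C[C@@H]1c2c(OCOC)c(C=O)c(OCOC)c(C=O)c2O[C@H]2[C@]1(C)CC[C@@]21C=C(C(C)C)CC[C@H]1C
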